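**Plan**

- Retrosynthesis: the two phenolic C–O bonds at C3' and C4' are cut back to two C–B bonds, and both of these to a single C3'–C4' aryne. The benzene ring carries the same group (OH) on the adjacent carbons C3' and C4', so the aryne may take up its two boryl groups in either sense.
- The aryne precursor, a 2-(trimethylsilyl)aryl triflate, is cut at C3'–Si and O–S back to a para-alkylphenol through its ortho-bromide. The chain is cut at C5–C6 into a Weinreb amide and a pentadecyl Grignard reagent.
- Forward: the C5–C6 bond is joined first and the ketone is masked as a dioxolane. The ring is then dressed (Br, O-silyl, silyl shift, triflate), the ketal is removed, and aryne diboration followed by C–B oxidation completes the catechol.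
- No ring is formed at any stage (the benzene ring is bought) and the target has no stereocentre. The position of the second oxygen follows from ortho-bromination of a para-blocked phenol.

Key step: step 8

Remark: ring carbons are numbered C1' (chain-bearing) to C6' and chain carbons C1 (benzylic) to C20; the target is achiral, so no stereodescriptors appear, and 1, 3 and 13 are taken as purchased.

**Step 1**
Reactants: 1 5-(4-hydroxyphenyl)pentanoic acid
Product: 2 5-(4-hydroxyphenyl)-N-methoxy-N-methylpentanamide
Conditions: MeNHOMe·HCl, EDC·HCl, N-methylmorpholine, CH2Cl2, 0 °C to rt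
Reagents that add atoms: N,O-dimethylhydroxylamine hydrochloride, CNOC.Cl
Why: Carbodiimide-mediated amide coupling (Weinreb amide formation), in which the activated acid should be captured by the amine far faster than by the weakly nucleophilic phenol, so the hydroxyl group needs no protection.

**Step 2**
Reactants: 2 5-(4-hydroxyphenyl)-N-methoxy-N-methylpentanamide; 3 1-bromopentadecane
Product: 5 1-(4-hydroxyphenyl)icosan-5-one, via pentadecylmagnesium bromide 4 (not isolated)
Conditions: 3, Mg, THF, reflux; then 2 added to 4 (2.3 equiv), THF, 0 °C to rt; 1 M HCl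
Reagents that add atoms: none
Why: Weinreb ketone synthesis, in which the first equivalent of 4 is spent on the phenol and the second adds to the amide to give a magnesium chelate that should not collapse before the acidic quench, so over-addition to a tertiary alcohol is not expected.

**Step 3**
Reactants: 5 1-(4-hydroxyphenyl)icosan-5-one
Product: 6 4-[4-(2-pentadecyl-1,3-dioxolan-2-yl)butyl]phenol
Conditions: ethylene glycol, p-toluenesulfonic acid monohydrate (cat.), toluene, reflux, Dean–Stark trap
Reagents that add atoms: ethylene glycol, OCCO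
Why: Acid-catalysed ketalisation driven by azeotropic removal of water, which should mask C5 against n-butyllithium in step 6 while the phenol stays untouched.

**Step 4**
Reactants: 6 4-[4-(2-pentadecyl-1,3-dioxolan-2-yl)butyl]phenol
Product: 7 2-bromo-4-[4-(2-pentadecyl-1,3-dioxolan-2-yl)butyl]phenol
Conditions: NBS (1.0 equiv), diisopropylamine (10 mol %), CH2Cl2, 0 °C
Reagents that add atoms: N-bromosuccinimide, O=C1CCC(=O)N1Br
Why: Electrophilic aromatic bromination directed by the hydroxyl group, whose para position is occupied by the chain, so bromine should enter at C3', and one equivalent of NBS under amine catalysis and non-acidic conditions should stop at the monobromide and spare the ketal.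

**Step 5**
Reactants: 7 2-bromo-4-[4-(2-pentadecyl-1,3-dioxolan-2-yl)butyl]phenol
Product: 8 {2-bromo-4-[4-(2-pentadecyl-1,3-dioxolan-2-yl)butyl]phenoxy}trimethylsilane
Conditions: (Me3Si)2NH, THF, reflux; evaporation, used crude
Reagents that add atoms: hexamethyldisilazane, C[Si](C)(C)N[Si](C)(C)C
Why: O-silylation of a phenol by a silazane, which gives ammonia as the only co-product, so the moisture-sensitive silyl ether should be obtained clean enough by evaporation alone.

**Step 6**
Reactants: 8 {2-bromo-4-[4-(2-pentadecyl-1,3-dioxolan-2-yl)butyl]phenoxy}trimethylsilane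
Product: 11 4-[4-(2-pentadecyl-1,3-dioxolan-2-yl)butyl]-2-(trimethylsilyl)phenyl trifluoromethanesulfonate, via aryllithium 9 (not isolated), via lithium 2-silylphenoxide 10 (not isolated)
Conditions: n-BuLi, THF, −78 °C; then Tf2O, −78 °C; NaHCO3 (aq)
Reagents that add atoms: trifluoromethanesulfonic anhydride, O=S(=O)(OS(=O)(=O)C(F)(F)F)C(F)(F)F
Why: Bromine–lithium exchange followed by retro-Brook rearrangement, in which aryllithium 9 should take the silyl group from the neighbouring oxygen to give the more stable phenoxide 10 with the C3'–Si bond in place, which Tf2O then sulfonylates on oxygen while the dioxolane shields C5.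

**Step 7**
Reactants: 11 4-[4-(2-pentadecyl-1,3-dioxolan-2-yl)butyl]-2-(trimethylsilyl)phenyl trifluoromethanesulfonate
Product: 12 4-(5-oxoicosyl)-2-(trimethylsilyl)phenyl trifluoromethanesulfonate
Conditions: 2 M HCl, THF, rt
Reagents that add atoms: water, O
Why: Acid-catalysed ketal hydrolysis under dilute aqueous acid, to which an aryl triflate is inert and under which the C–Si bond, on a ring deactivated by the triflate, should resist protodesilylation.

**Step 8**
Reactants: 12 4-(5-oxoicosyl)-2-(trimethylsilyl)phenyl trifluoromethanesulfonate; 13 bis(pinacolato)diboron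
Product: 15 1-[3,4-bis(4,4,5,5-tetramethyl-1,3,2-dioxaborolan-2-yl)phenyl]icosan-5-one, via 4-(5-oxoicosyl)benzyne 14 (not isolated)
Conditions: Pt(dba)2 (5 mol %), 1-adamantyl isocyanide (20 mol %), KF, 18-crown-6, 13 (1.5 equiv), DME, 80 °C
Reagents that add atoms: none
Why: Fluoride attacks silicon of 12 and triflate leaves from the neighbouring carbon, releasing aryne 14 only as fast as the crown ether brings KF into solution, while the B–B bond of 13 adds oxidatively to zerovalent platinum to give a cis-bis(boryl) complex of divalent platinum, the strained C3'–C4' triple bond inserts into one Pt–B bond, and C–B reductive elimination should deliver 15 and return zerovalent platinum. The closest known reaction type is the platinum-catalysed cis-diboration of alkynes and its extension to arynes released from 2-silylaryl triflates. No ring is closed and no stereocentre is created, so neither a mode of closure nor a stereocontrol element is involved. Regioselectivity is not required, because the two boryl groups are identical and the weak polarisation of the aryne by the remote chain is therefore without consequence. The selectivity that is needed is chemoselectivity for insertion over aryne oligomerisation, which the slow release of 14 and the excess of 13 should secure, and for the aryne over the C5 ketone, which neither fluoride nor the boryl–platinum species should touch under these conditions.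

**Step 9**
Reactants: 15 1-[3,4-bis(4,4,5,5-tetramethyl-1,3,2-dioxaborolan-2-yl)phenyl]icosan-5-one
Product: 16 1-(3,4-dihydroxyphenyl)icosan-5-one
Conditions: NaBO3·4H2O, THF/H2O (1:1), rt, argon; then 1 M HCl to pH 3
Reagents that add atoms: sodium perborate tetrahydrate, O.O.O.O.[Na+].[O-]OB=O
Why: Oxidation of arylboronates to phenols, in which the peroxo nucleophile adds to each boron and the aryl group shifts from boron to oxygen so that each hydroxyl takes exactly the place of its boron, while the mild, non-acidic perborate should spare the dialkyl ketone from Baeyer–Villiger oxidation.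

**Compound list**

1 | 5-(4-hydroxyphenyl)pentanoic acid | OC(=O)CCCCc1ccc(O)cc1 | starting material
2 | 5-(4-hydroxyphenyl)-N-methoxy-N-methylpentanamide | CON(C)C(=O)CCCCc1ccc(O)cc1 | intermediate
3 | 1-bromopentadecane | CCCCCCCCCCCCCCCBr | starting material
4 | pentadecylmagnesium bromide | CCCCCCCCCCCCCCC[Mg]Br | intermediate (not isolated)
5 | 1-(4-hydroxyphenyl)icosan-5-one | CCCCCCCCCCCCCCCC(=O)CCCCc1ccc(O)cc1 | intermediate
6 | 4-[4-(2-pentadecyl-1,3-dioxolan-2-yl)butyl]phenol | CCCCCCCCCCCCCCCC1(CCCCc2ccc(O)cc2)OCCO1 | intermediate
7 | 2-bromo-4-[4-(2-pentadecyl-1,3-dioxolan-2-yl)butyl]phenol | CCCCCCCCCCCCCCCC1(CCCCc2ccc(O)c(Br)c2)OCCO1 | intermediate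
8 | {2-bromo-4-[4-(2-pentadecyl-1,3-dioxolan-2-yl)butyl]phenoxy}trimethylsilane | CCCCCCCCCCCCCCCC1(CCCCc2ccc(O[Si](C)(C)C)c(Br)c2)OCCO1 | intermediate
9 | {5-[4-(2-pentadecyl-1,3-dioxolan-2-yl)butyl]-2-[(trimethylsilyl)oxy]phenyl}lithium | CCCCCCCCCCCCCCCC1(CCCCc2ccc(O[Si](C)(C)C)c([Li])c2)OCCO1 | intermediate (not isolated)
10 | lithium 4-[4-(2-pentadecyl-1,3-dioxolan-2-yl)butyl]-2-(trimethylsilyl)phenoxide | CCCCCCCCCCCCCCCC1(CCCCc2ccc([O-])c([Si](C)(C)C)c2)OCCO1.[Li+] | intermediate (not isolated)
11 | 4-[4-(2-pentadecyl-1,3-dioxolan-2-yl)butyl]-2-(trimethylsilyl)phenyl trifluoromethanesulfonate | CCCCCCCCCCCCCCCC1(CCCCc2ccc(OS(=O)(=O)C(F)(F)F)c([Si](C)(C)C)c2)OCCO1 | intermediate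
12 | 4-(5-oxoicosyl)-2-(trimethylsilyl)phenyl trifluoromethanesulfonate | CCCCCCCCCCCCCCCC(=O)CCCCc1ccc(OS(=O)(=O)C(F)(F)F)c([Si](C)(C)C)c1 | intermediate
13 | bis(pinacolato)diboron | CC1(C)OB(OC1(C)C)B1OC(C)(C)C(C)(C)O1 | starting material
14 | 1-(3,4-didehydrophenyl)icosan-5-one (4-(5-oxoicosyl)benzyne) | CCCCCCCCCCCCCCCC(=O)CCCCC1=CC#CC=C1 | intermediate (not isolated)
15 | 1-[3,4-bis(4,4,5,5-tetramethyl-1,3,2-dioxaborolan-2-yl)phenyl]icosan-5-one | CCCCCCCCCCCCCCCC(=O)CCCCc1ccc(B2OC(C)(C)C(C)(C)O2)c(B2OC(C)(C)C(C)(C)O2)c1 | intermediate
16 | 1-(3,4-dihydroxyphenyl)icosan-5-one | CCCCCCCCCCCCCCCC(=O)CCCCc1ccc(O)c(O)c1 | target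

**Step count**

Total step count: 9.
Longest linear sequence: 9 steps (1 to 16); reagent 4 is made and used up within step 2, and 13 enters in step 8.

**Steps most likely to fail**

1. Step 8. Oligomerisation of the aryne, or its capture by fluoride-activated diboron or by the isocyanide ligand, may outrun insertion into the boryl–platinum bond. The fallback gives up the aryne and brings in the second oxygen by formylation and Dakin oxidation. It sets out from phenol ketone 5. MgCl2, Et3N and paraformaldehyde in MeCN at reflux should formylate the magnesium phenoxide at the only free activated position, ortho to oxygen, to give 2-hydroxy-5-(5-oxoicosyl)benzaldehyde F1. H2O2 and NaOH in aqueous THF at 0 °C to rt should then effect the Dakin oxidation, in which the aryl group migrates to oxygen to give 2-hydroxy-5-(5-oxoicosyl)phenyl formate F2. This formate is hydrolysed in the same flask, and the sequence comes back to the route at target 16.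

2. Step 6. The aryllithium may be quenched by adventitious proton sources or by the 1-bromobutane formed before the silyl group has migrated. The waxy substrate may also precipitate at −78 °C, and sulfonylation of the hindered phenoxide may stay incomplete. The fallback replaces halogen exchange and silyl shift by directed ortho-metalation and sets out from phenol ketal 6.
   - Isopropyl isocyanate with catalytic Et3N in CH2Cl2 should give 4-[4-(2-pentadecyl-1,3-dioxolan-2-yl)butyl]phenyl N-(propan-2-yl)carbamate F3.
   - In one flask, TMSOTf (1.05 equiv) and TMEDA in Et2O at 0 °C silylate nitrogen to give the N-silylated carbamate F4. n-BuLi and TMEDA at −78 °C then lithiate ortho to the carbamate to give the ortho-lithiated carbamate F5. TMSCl gives the C,N-bis-silylated carbamate F6, and aqueous NH4Cl work-up cleaves the N–Si bond to leave the 2-(trimethylsilyl)aryl N-(propan-2-yl)carbamate F7.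
   - DBU and Et2NH in MeCN at 40 °C should release 4-[4-(2-pentadecyl-1,3-dioxolan-2-yl)butyl]-2-(trimethylsilyl)phenol F8. N-phenylbis(trifluoromethanesulfonimide) triflates it in the same flask, and the sequence comes back to the route at ketal triflate 11.

3. Step 9. The emerging catechol may be oxidised further to the ortho-quinone in the basic peroxide medium, and oxidation of the second, hindered C–B bond may stay incomplete, so that chromatography of the free catechol becomes lossy. The fallback isolates the catechol in protected form and sets out from bis-boronate 15. Oxidation with H2O2 in THF and pH 7 phosphate buffer at 0 °C is followed, without purification of the crude catechol, by Ac2O, pyridine and catalytic 4-(dimethylamino)pyridine. This should give the air-stable 4-(5-oxoicosyl)-1,2-phenylene diacetate F9, which can be purified at leisure. Methanolysis with HCl in MeOH at rt under argon then comes back to the route at target 16.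

**Further compounds**

F1 | step 8 | 2-hydroxy-5-(5-oxoicosyl)benzaldehyde | CCCCCCCCCCCCCCCC(=O)CCCCc1ccc(O)c(C=O)c1
F2 | step 8 | 2-hydroxy-5-(5-oxoicosyl)phenyl formate | CCCCCCCCCCCCCCCC(=O)CCCCc1ccc(O)c(OC=O)c1
F3 | step 6 | 4-[4-(2-pentadecyl-1,3-dioxolan-2-yl)butyl]phenyl N-(propan-2-yl)carbamate | CCCCCCCCCCCCCCCC1(CCCCc2ccc(OC(=O)NC(C)C)cc2)OCCO1
F4 | step 6 | 4-[4-(2-pentadecyl-1,3-dioxolan-2-yl)butyl]phenyl N-(propan-2-yl)-N-(trimethylsilyl)carbamate | CCCCCCCCCCCCCCCC1(CCCCc2ccc(OC(=O)N(C(C)C)[Si](C)(C)C)cc2)OCCO1
F5 | step 6 | 2-lithio-4-[4-(2-pentadecyl-1,3-dioxolan-2-yl)butyl]phenyl N-(propan-2-yl)-N-(trimethylsilyl)carbamate | CCCCCCCCCCCCCCCC1(CCCCc2ccc(OC(=O)N(C(C)C)[Si](C)(C)C)c([Li])c2)OCCO1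
F6 | step 6 | 4-[4-(2-pentadecyl-1,3-dioxolan-2-yl)butyl]-2-(trimethylsilyl)phenyl N-(propan-2-yl)-N-(trimethylsilyl)carbamate | CCCCCCCCCCCCCCCC1(CCCCc2ccc(OC(=O)N(C(C)C)[Si](C)(C)C)c([Si](C)(C)C)c2)OCCO1
F7 | step 6 | 4-[4-(2-pentadecyl-1,3-dioxolan-2-yl)butyl]-2-(trimethylsilyl)phenyl N-(propan-2-yl)carbamate | CCCCCCCCCCCCCCCC1(CCCCc2ccc(OC(=O)NC(C)C)c([Si](C)(C)C)c2)OCCO1
F8 | step 6 | 4-[4-(2-pentadecyl-1,3-dioxolan-2-yl)butyl]-2-(trimethylsilyl)phenol | CCCCCCCCCCCCCCCC1(CCCCc2ccc(O)c([Si](C)(C)C)c2)OCCO1
F9 | step 9 | 4-(5-oxoicosyl)-1,2-phenylene diacetate | CCCCCCCCCCCCCCCC(=O)CCCCc1ccc(OC(C)=O)c(OC(C)=O)c1
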